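Numbering (pinane): C2 is the spiro carbon, C1 and C5 the bridgeheads, C6 the CMe2 carbon, C7 the CH2 bridge, C10 the pyran CH2, and C4' the CH(iPr) carbon of the pyran ring.
Cuts: (a) a retro-hetero-Diels–Alder reaction at O–C2 and C10–C4' gives (+)-β-pinene and isobutylidenesyncarpic acid; (b) C7H2 is raised to C7=O; (c) a retro-[2+2] at C1–C6 and C5–C7 opens both carbocycles to an acyclic geranic acid amide.
Enabling feature: in the cyclobutane C1–C7–C5–C6 the gem-dimethyl carbon C6 faces the unsubstituted C7, and C1 and C5 are also joined by the chain C2–C3–C4. This is the pattern of a crossed [2+2] union of a prenyl alkene (C5=C6) with a C1=C7 cumulene held three atoms away.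
Forward order: the amide is made first. The six- and four-membered carbocycles then close together (keteniminium [2+2]). The two helpers (auxiliary, C7 oxygen) are removed, and the dihydropyran ring is closed last by a domino Knoevenagel/hetero-Diels–Alder reaction.
Stereochemistry: C1 and C5 come from the C2-symmetric (2S,5S)-2,5-dimethylpyrrolidine auxiliary. C2 and C4' come from the pinene, by attack opposite to the CMe2 bridge with C3 endo and C1 exo.

Key step: step 2

Assumption: syncarpic acid, (E)-geranic acid and (2S,5S)-2,5-dimethylpyrrolidine are taken as catalogue compounds.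

Step 1
Reactants: 1 (E)-geranic acid; 2 (2S,5S)-2,5-dimethylpyrrolidine
Product: 4 (E)-1-[(2S,5S)-2,5-dimethylpyrrolidin-1-yl]-3,7-dimethylocta-2,6-dien-1-one, via geranoyl chloride 3 (not isolated)
Conditions: (COCl)2, DMF (cat.), CH2Cl2, 0 °C to rt; evaporate; then 2, aq. NaOH, CH2Cl2, 0 °C
Reagents that add atoms: none
Why: Acid chloride formation and Schotten–Baumann acylation are standard amide chemistry, the two-phase inorganic base avoids the tertiary-amine-induced ketene formation that would move the conjugated double bond, and no stereocenter is formed because both come in with 2.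

Step 2
Reactants: 4 (E)-1-[(2S,5S)-2,5-dimethylpyrrolidin-1-yl]-3,7-dimethylocta-2,6-dien-1-one
Product: 7 (1R,5S)-7,7-dimethyl-2-methylidenebicyclo[3.1.1]heptan-6-one, via vinylketeniminium triflate 5 (not isolated), via bicyclic cyclobutaniminium triflate 6 (not isolated)
Conditions: Tf2O, 2,4,6-collidine, ClCH2CH2Cl (0.01 M), 0 to 80 °C; then H2O, 60 °C
Reagents that add atoms: water, O
Why: Proposed new method: Tf2O converts amide 4 into its O-triflyl iminium ion, collidine takes a proton from the C10 methyl group (the group cis to the activated carbonyl carbon), and loss of triflate gives vinylketeniminium ion 5, in which C7 is the strongest electrophile of the molecule. The prenyl carbon C5 attacks C7 in the plane of the C1 substituents and closes the six-membered ring C7–C1–C2–C3–C4–C5 (6-exo at the alkene), the positive charge builds up on the tertiary carbon C6, and the enamine carbon C1 collapses onto C6 and closes the four-membered ring (bond C1–C6), so that one asynchronous crossed [2+2] event makes both carbocycles and is driven by the energy of the cumulated iminium ion. The closest known reaction types are the thermal vinylketene–alkene [2+2] closure of geranoyl chloride to the racemic bicyclo[3.1.1]heptan-6-one and the intramolecular keteniminium–alkene [2+2] cycloaddition steered by C2-symmetric 2,5-dimethylpyrrolidine, and their union on an unsaturated amide and on a crossed adduct is the new element. C1 and C5 arise together and can only be cis-bridged, so only the sense of twist of the alkene over the cumulene is open; on the face that the tether allows, one of the two quadrants next to nitrogen holds a ring methyl group of the (2S,5S)-auxiliary, the CMe2 end should swing into the empty one, and this should give the (1R,5S) ion 6. The step needs crossed and not straight regiochemistry, which the gem-dimethyl group secures by placing the charge on C6, and [2+2] and not [4+2] periselectivity, which the anti-Bredt alkene of the alternative bicyclo[3.3.1] adduct secures, while high dilution holds back dimerization. Water then hydrolyses 6 to ketone 7 and releases the auxiliary.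

Step 3
Reactants: 7 (1R,5S)-7,7-dimethyl-2-methylidenebicyclo[3.1.1]heptan-6-one
Product: 9 (1R,5R)-(+)-β-pinene, via hydrazone 8 (not isolated)
Conditions: N2H4·H2O, KOH, diethylene glycol, 120 then 200 °C, product distilled off
Reagents that add atoms: none
Why: Wolff–Kishner reduction of the strained, unhindered cyclobutanone through hydrazone 8 removes the helper oxygen at C7, a conversion with close precedent on this very ring system, the isolated exocyclic alkene is inert to hydroxide, and the bridgehead centers C1 and C5 cannot epimerize.

Step 4
Reactants: 9 (1R,5R)-(+)-β-pinene; 10 syncarpic acid (2,2,4,4-tetramethylcyclohexane-1,3,5-trione); 11 isobutyraldehyde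
Product: 13 (1'S,2S,4S,5'R)-4-isopropyl-6,6,6',6',8,8-hexamethyl-3,4-dihydrospiro[chromene-2,2'-bicyclo[3.1.1]heptane]-5,7(6H,8H)-dione (target), via isobutylidenesyncarpic acid 12 (not isolated)
Conditions: ethylenediammonium diacetate (10 mol %), 4 Å MS, toluene, 80 °C, sealed tube
Reagents that add atoms: none
Why: Domino Knoevenagel condensation and inverse-electron-demand hetero-Diels–Alder reaction, well known for alkylidene-1,3-diones and 1,1-disubstituted terpene alkenes: oxadiene 12 binds its oxygen to the more substituted C2 and C4' to C10, comes from the face of 9 opposite to the CMe2 bridge (sets C2), and keeps its isopropyl group outside with C3H2 endo and the bridgehead C1 with its C7H2 bridge exo (sets C4').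

Compound list
1 | (E)-geranic acid | CC(C)=CCC/C(C)=C/C(=O)O | starting material
2 | (2S,5S)-2,5-dimethylpyrrolidine | C[C@H]1CC[C@H](C)N1 | starting material
3 | geranoyl chloride | CC(C)=CCC/C(C)=C/C(=O)Cl | intermediate
4 | (E)-1-[(2S,5S)-2,5-dimethylpyrrolidin-1-yl]-3,7-dimethylocta-2,6-dien-1-one | CC(C)=CCC/C(C)=C/C(=O)N1[C@@H](C)CC[C@@H]1C | intermediate
5 | vinylketeniminium triflate (CH2=C(homoprenyl)–CH=C=N+ of the auxiliary) | C=C(CCC=C(C)C)C=C=[N+]1[C@@H](C)CC[C@@H]1C.[O-]S(=O)(=O)C(F)(F)F | intermediate
6 | (1R,5S)-bicyclic cyclobutaniminium triflate | CC1(C)[C@@H]2CCC(=C)[C@H]1C2=[N+]3[C@@H](C)CC[C@@H]3C.[O-]S(=O)(=O)C(F)(F)F | intermediate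
7 | (1R,5S)-7,7-dimethyl-2-methylidenebicyclo[3.1.1]heptan-6-one | CC1(C)[C@@H]2CCC(=C)[C@H]1C2=O | intermediate
8 | hydrazone of 7 | CC1(C)[C@@H]2CCC(=C)[C@H]1C2=NN | intermediate
9 | (1R,5R)-(+)-β-pinene | CC1(C)[C@@H]2CCC(=C)[C@H]1C2 | intermediate
10 | syncarpic acid | CC1(C)C(=O)CC(=O)C(C)(C)C1=O | starting material
11 | isobutyraldehyde | CC(C)C=O | starting material
12 | isobutylidenesyncarpic acid (2,2,4,4-tetramethyl-6-(2-methylpropylidene)cyclohexane-1,3,5-trione) | CC(C)C=C1C(=O)C(C)(C)C(=O)C(C)(C)C1=O | intermediate
13 | target, CNP0534730.3 | CC(C)[C@@H]1C[C@]2(CC[C@@H]3C[C@H]2C3(C)C)OC2=C1C(=O)C(C)(C)C(=O)C2(C)C | target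

Total step count: 4. Longest linear sequence: 4 steps (1 → 4 → 7 → 9 → 13).

Steps most likely to fail

1. Step 2 (labelled step). Three processes may spoil it: low or reversed facial selectivity in the twist of the alkene over the cumulene, proton loss from C3H2 in place of C10H3 during formation of the cumulene, and acid-promoted migration of the exocyclic double bond.
The fallback sets out from 1 (through acid chloride 3) and comes back at 7. It uses known chemistry only.
- Acid chloride 3 is heated with Et3N in toluene under high dilution. The vinylketene F1 closes by the known thermal [2+2] cycloaddition to the racemic ketone F2.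
- F2 is resolved by addition of lithiated (S)-N,S-dimethyl-S-phenylsulfoximine (n-BuLi, THF, −78 °C). The carbanion should come from the side of the three-carbon bridge, because a C6 methyl group blocks the other face.
- The diastereomeric adducts are separated by chromatography. Thermolysis of the β-hydroxysulfoximine F3 (toluene, 110 °C) returns 7.

2. Step 4. The oxadiene may be consumed by Michael addition of a second molecule of 10. The pinene may be opened or isomerized by acid or amine. An ene reaction may compete, and endo/exo discrimination at C4' may be weak.
The fallback sets out from 10 and 11 and comes back at 12, and so at 13.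
- 10 and 11 are joined reductively (L-proline, diethyl 2,6-dimethyl-1,4-dihydropyridine-3,5-dicarboxylate, CH2Cl2, rt) to 2-isobutylsyncarpic acid F4.
- F4 is dehydrogenated in the presence of 9 (Ag2O, TEMPO, toluene, 60 °C). 12 is then released slowly, free of aldehyde, amine, water and unalkylated 10, and is trapped at once by 9.

3. Step 3. The volatile product may be lost. Hydroxide may cleave the non-enolisable cyclobutanone (Haller–Bauer-type ring opening) before the hydrazone has formed. The double bond may migrate at 200 °C.
The fallback sets out from 7 and comes back at 13, with the order of events reversed.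
- 7 serves as the dienophile under the conditions of step 4 and should give the keto adduct F5, with attack again opposite to the CMe2 bridge.
- Only the strained cyclobutanone, and neither of the two carbonyl groups flanked by quaternary carbons, condenses with TsNHNH2 (EtOH, rt) to the tosylhydrazone F6.
- Catecholborane (CHCl3, −10 °C), then NaOAc·3H2O (reflux), reduces C7 to CH2.

Further compounds
F1 | step 2 | vinylketene from geranoyl chloride | C=C(CCC=C(C)C)C=C=O
F2 | step 2 | racemic 7,7-dimethyl-2-methylidenebicyclo[3.1.1]heptan-6-one | CC1(C)C2CCC(=C)C1C2=O
F3 | step 2 | β-hydroxysulfoximine from (1R,5S)-ketone and the (S)-sulfoximine | CC1(C)[C@@H]2CCC(=C)[C@H]1[C@@]2(O)C[S@@](=O)(=NC)c1ccccc1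
F4 | step 4 | 2-isobutylsyncarpic acid (enol form) | CC(C)CC1=C(O)C(C)(C)C(=O)C(C)(C)C1=O
F5 | step 3 | keto adduct (target with C7=O) | CC(C)[C@@H]1C[C@]2(CC[C@@H]3C(=O)[C@H]2C3(C)C)OC2=C1C(=O)C(C)(C)C(=O)C2(C)C
F6 | step 3 | tosylhydrazone of F5 | CC(C)[C@@H]1C[C@]2(CC[C@@H]3C(=NNS(=O)(=O)c4ccc(C)cc4)[C@H]2C3(C)C)OC2=C1C(=O)C(C)(C)C(=O)C2(C)C
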